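## Retrosynthetic overview

1. The key cut is the interflavan C4(upper)–C6(lower) bond: the upper unit is an electrophilic flav-3-ene oxide, the lower unit a ring-A nucleophile carried as its all-cis 3,4-diacetate.
2. The upper oxide comes from the (2R)-flav-3-ene (epoxidation anti to the 2-aryl group). The lower all-cis diol comes from the (2S)-flav-3-ene (Woodward cis-hydroxylation, both oxygens delivered syn to the 2-aryl group).
3. Both flav-3-enes (ring C of each unit) come from one chalcone-derived allylic alcohol by enantioselective chiral Brønsted acid cyclodehydration; the catalyst enantiomer selects the series.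
4. The chalcone comes from gallacetophenone 3,4-dibenzyl ether and 4-(benzyloxy)benzaldehyde (rings A and B are bought as arenes).
5. Ring order: ring C of the upper and lower units in parallel, then C4–C6 coupling, deacetylation, hydrogenolysis.

Assumption: the acid enantiomer written as (R) in step 4 is taken to give the (2R)-flavene (if the sense is opposite, the two enantiomers are exchanged between steps 4 and 5); flavan numbering is used, and α/β mean below/above the plane with ring A drawn on the left and O1 at the top.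

## Route

Step 1
Reactants: 1 1-(2,3,4-trihydroxyphenyl)ethanone (gallacetophenone)
Product: 2 1-[3,4-bis(benzyloxy)-2-hydroxyphenyl]ethanone
Conditions: BnBr (2.1 eq), K2CO3 (2.2 eq), DMF, rt to 50 °C
Reagents that add atoms: benzyl bromide, BrCc1ccccc1
Why: Williamson ether synthesis under weak base; the 2-OH is locked in a hydrogen bond to the acetyl group and stays free, so only the 3- and 4-hydroxyls are benzylated.

Step 2
Reactants: 2 1-[3,4-bis(benzyloxy)-2-hydroxyphenyl]ethanone; 3 4-(benzyloxy)benzaldehyde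
Product: 4 (E)-1-[3,4-bis(benzyloxy)-2-hydroxyphenyl]-3-[4-(benzyloxy)phenyl]prop-2-en-1-one
Conditions: KOH (50% aq.), EtOH, rt, 36 h; then dilute HCl
Reagents that add atoms: none
Why: Claisen–Schmidt aldol condensation of a methyl ketone with a non-enolisable aldehyde; E1cB dehydration gives the conjugated E-enone.

Step 3
Reactants: 4 (E)-2'-hydroxychalcone
Product: 5 (E)-1-[3,4-bis(benzyloxy)-2-hydroxyphenyl]-3-[4-(benzyloxy)phenyl]prop-2-en-1-ol (racemic)
Conditions: NaBH4 (1.5 eq), THF/EtOH, 0 °C; aq. NaHCO3 work-up; crude 5 used at once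
Reagents that add atoms: none
Why: Borohydride 1,2-reduction of a 2'-hydroxychalcone (the phenoxide-deactivated enone takes hydride at the carbonyl carbon); the carbinol centre is racemic and is erased in the next step, so no stereocentre of the target is set here.

Step 4
Reactants: 5 racemic allylic alcohol
Product: 6 (2R)-7,8-bis(benzyloxy)-2-[4-(benzyloxy)phenyl]-2H-chromene (2-aryl β)
Conditions: (R)-3,3'-bis(2,4,6-triisopropylphenyl)-BINOL N-triflylphosphoramide (5 mol%), 4 Å MS, toluene, −78 to −60 °C; Et3N quench; product kept cold and dark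
Reagents that add atoms: none
Why: Chiral Brønsted acid-catalysed dehydrative intramolecular allylic substitution (contact-ion-pair catalysis), a reaction class established for closely related chalcone-derived allylic alcohols: ionisation of 5 erases the carbinol centre to a delocalised o-hydroxybenzyl/cinnamyl cation held by the chiral phosphoramide anion, and the phenol oxygen closes on one face of the aryl-bearing terminus, which sets C2 (the first stereocentre carried to the target); a modest shortfall in ee is removed later because the coupling in step 7 turns minor enantiomers into separable diastereomers.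

Step 5
Reactants: 5 racemic allylic alcohol
Product: 7 (2S)-7,8-bis(benzyloxy)-2-[4-(benzyloxy)phenyl]-2H-chromene (2-aryl α)
Conditions: (S)-3,3'-bis(2,4,6-triisopropylphenyl)-BINOL N-triflylphosphoramide (5 mol%), 4 Å MS, toluene, −78 to −60 °C; Et3N quench; product kept cold and dark
Reagents that add atoms: none
Why: The same stereoablative chiral Brønsted acid-catalysed intramolecular allylic substitution with the mirror-image catalyst, which sets C2 of the lower unit as S (aryl α).

Step 6
Reactants: 7 (2S)-flav-3-ene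
Product: 10 (2R,3S,4R)-7,8-bis(benzyloxy)-2-[4-(benzyloxy)phenyl]chroman-3,4-diyl diacetate (all-cis), via iodo acetate 8 (not isolated), via hydroxy acetate 9 (not isolated)
Conditions: I2 (1.05 eq), AgOAc (2.2 eq), AcOH, rt, dark; then H2O (1.5 eq), 50 °C; filter, evaporate; then Ac2O, pyridine, DMAP (cat.), rt
Reagents that add atoms: silver acetate, CC(=O)[O-].[Ag+]; water, O; acetic anhydride, CC(=O)OC(C)=O
Why: Woodward–Prévost cis-hydroxylation: acetyl hypoiodite puts iodine on C3 anti to the 2-aryl group and acetate on benzylic C4, the C4 acetate then displaces iodide at C3 with inversion through a 1,3-dioxolan-2-ylium ion that water opens to the cis-hydroxy acetate, so both oxygens end up on the aryl face (3α,4α, all-cis); acetylation caps the diol.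

Step 7
Reactants: 6 (2R)-flav-3-ene; 10 all-cis diacetate (3 eq, excess recovered)
Product: 12 hexa-O-benzyl dimer 3,4-di-O-acetate, via flavene oxide 11 (not isolated)
Conditions: DMDO (1.1 eq, acetone), CH2Cl2, −40 °C, volatiles removed cold; then 10, TRIP (5 mol%, the matched enantiomer for the drawn configuration), 4 Å MS, CH2Cl2, 11 added over 2 h, −78 to −50 °C; Et3N quench
Reagents that add atoms: dimethyldioxirane (DMDO), CC1(C)OO1
Why: Proposed new method: Brønsted-acid organocatalysed, stereoinvertive Friedel–Crafts opening of a flav-3-ene oxide by ring A of a second flavan unit. DMDO first epoxidises 6 anti to the 2-aryl group (3α,4α-oxirane 11). The chiral phosphoric acid then protonates the oxirane, whose benzylic C4–O bond is weakened by the para 7-benzyloxy group and the ring oxygen, giving a tight C4 carbenium–phosphate pair with the C3 oxygen held on the α face. The most electron-rich free position of 10 (C6, ortho to 7-OBn and para to O1; C5 is peri-hindered and only singly activated) attacks from the β face, which forms the C4–C6 bond, sets C4 (4β, 3,4-trans) and frees the 3-OH. The acetates on 10 block O-alkylation and keep its own C4 from ionising under this weak acid. The closest known reaction types are chiral phosphoric acid-catalysed Friedel–Crafts ring opening of aryl epoxides and arene additions to benzylic cation or quinone methide ion pairs, and Lewis acid-promoted C4–C6/C8 coupling of 4-oxygenated flavans.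

Step 8
Reactants: 12 dimer diacetate
Product: 13 hexa-O-benzyl derivative of the target
Conditions: K2CO3 (0.3 eq), MeOH/THF, 0 °C to rt
Reagents that add atoms: none
Why: Base-catalysed transesterification (Zemplén-type methanolysis) removes both acetates; benzyl ethers and all stereocentres are untouched (no carbonyl or free 4'-OH through which a centre could epimerise).

Step 9
Reactants: 13 hexabenzyl dimer
Product: 14 CNP0391561.2
Conditions: H2 (1 atm), Pd(OH)2/C (20 wt%), THF/MeOH, rt, stopped at full conversion; filtered under argon, lyophilised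
Reagents that add atoms: none
Why: Catalytic hydrogenolysis of the six aryl benzyl ethers; the neutral medium, low pressure and short reaction time are chosen to leave the benzylic C4–OH of the lower unit and the C4–C6 bond intact, and no stereocentre is touched.

## Compound list

1 | 1-(2,3,4-trihydroxyphenyl)ethanone (gallacetophenone) | CC(=O)c1ccc(O)c(O)c1O | starting material
2 | 1-[3,4-bis(benzyloxy)-2-hydroxyphenyl]ethanone | CC(=O)c1ccc(OCc2ccccc2)c(OCc2ccccc2)c1O | intermediate
3 | 4-(benzyloxy)benzaldehyde | O=Cc1ccc(OCc2ccccc2)cc1 | starting material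
4 | (E)-1-[3,4-bis(benzyloxy)-2-hydroxyphenyl]-3-[4-(benzyloxy)phenyl]prop-2-en-1-one | O=C(/C=C/c1ccc(OCc2ccccc2)cc1)c1ccc(OCc2ccccc2)c(OCc2ccccc2)c1O | intermediate
5 | (E)-1-[3,4-bis(benzyloxy)-2-hydroxyphenyl]-3-[4-(benzyloxy)phenyl]prop-2-en-1-ol, racemic at the carbinol carbon | OC(/C=C/c1ccc(OCc2ccccc2)cc1)c1ccc(OCc2ccccc2)c(OCc2ccccc2)c1O | intermediate
6 | (2R)-7,8-bis(benzyloxy)-2-[4-(benzyloxy)phenyl]-2H-chromene (flav-3-ene, 2-aryl β) | C(c1ccccc1)Oc1ccc(cc1)[C@@H]1Oc2c(OCc3ccccc3)c(OCc3ccccc3)ccc2C=C1 | intermediate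
7 | (2S)-7,8-bis(benzyloxy)-2-[4-(benzyloxy)phenyl]-2H-chromene (flav-3-ene, 2-aryl α) | C(c1ccccc1)Oc1ccc(cc1)[C@H]1Oc2c(OCc3ccccc3)c(OCc3ccccc3)ccc2C=C1 | intermediate
8 | (2R,3R,4R)-7,8-bis(benzyloxy)-2-[4-(benzyloxy)phenyl]-3-iodochroman-4-yl acetate (2,3-trans-3,4-trans; iodine anti to the 2-aryl group; not isolated) | C(c1ccccc1)Oc1ccc(cc1)[C@H]1Oc2c(OCc3ccccc3)c(OCc3ccccc3)ccc2[C@@H](OC(C)=O)[C@@H]1I | intermediate
9 | (2R,3R,4R)-7,8-bis(benzyloxy)-2-[4-(benzyloxy)phenyl]-4-hydroxychroman-3-yl acetate (all-cis; the 4-O-acetyl regioisomer also forms; not isolated) | C(c1ccccc1)Oc1ccc(cc1)[C@H]1Oc2c(OCc3ccccc3)c(OCc3ccccc3)ccc2[C@@H](O)[C@H]1OC(C)=O | intermediate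
10 | (2R,3S,4R)-7,8-bis(benzyloxy)-2-[4-(benzyloxy)phenyl]chroman-3,4-diyl diacetate (all-cis; tri-O-benzylteracacidin diacetate) | C(c1ccccc1)Oc1ccc(cc1)[C@H]1Oc2c(OCc3ccccc3)c(OCc3ccccc3)ccc2[C@@H](OC(C)=O)[C@H]1OC(C)=O | intermediate
11 | (2S,3R,4R)-7,8-bis(benzyloxy)-2-[4-(benzyloxy)phenyl]-3,4-epoxychroman (3α,4α-oxirane, trans to the 2β-aryl group; not isolated) | C(c1ccccc1)Oc1ccc(cc1)[C@@H]1Oc2c(OCc3ccccc3)c(OCc3ccccc3)ccc2[C@H]2O[C@@H]12 | intermediate
12 | hexa-O-benzyl dimer 3,4-di-O-acetate: upper unit 2β-aryl, 3α-OH, 4β-aryl, bonded through C4 to C6 of the all-cis lower unit, which carries 3α- and 4α-OAc; benzyl on O7, O8 and O4' of both units | C(c6ccccc6)Oc1ccc([C@H]2Oc3c(cc([C@H]4c5ccc(OCc6ccccc6)c(OCc6ccccc6)c5O[C@@H](c5ccc(OCc6ccccc6)cc5)[C@@H]4O)c(OCc6ccccc6)c3OCc6ccccc6)[C@@H](OC(C)=O)[C@H]2OC(C)=O)cc1 | intermediate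
13 | hexa-O-benzyl derivative of the target (free 3-OH on the upper unit, free 3α- and 4α-OH on the lower unit) | C(c6ccccc6)Oc1ccc([C@H]2Oc3c(cc([C@H]4c5ccc(OCc6ccccc6)c(OCc6ccccc6)c5O[C@@H](c5ccc(OCc6ccccc6)cc5)[C@@H]4O)c(OCc6ccccc6)c3OCc6ccccc6)[C@@H](O)[C@H]2O)cc1 | intermediate
14 | (2R,3R,4R)-6-[(2S,3R,4S)-3,7,8-trihydroxy-2-(4-hydroxyphenyl)chroman-4-yl]-2-(4-hydroxyphenyl)chroman-3,4,7,8-tetraol | Oc1ccc([C@H]2Oc3c(cc([C@H]4c5ccc(O)c(O)c5O[C@@H](c5ccc(O)cc5)[C@@H]4O)c(O)c3O)[C@@H](O)[C@H]2O)cc1 | target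

## Step count and risks

Total step count: 9. Longest linear sequence: 8 steps (1, 2, 3, 5, 6, 7, 8, 9).

The three steps most likely to fail:

Step 7, the new organocatalytic oxide-opening coupling. The oxide 11 may rearrange by hydride shift to the flavan-3-one, may be captured by ring A of the product (oligomers), or may open with poor 4β selectivity. The fallback uses known chemistry, sets out from 6 and comes back at 12. OsO4 (cat.)/NMO in acetone/H2O dihydroxylates 6 anti to the 2-aryl group to give (2S,3R,4R)-7,8-bis(benzyloxy)-2-[4-(benzyloxy)phenyl]chroman-3,4-diol F1. BnSH in AcOH exchanges the benzylic 4-OH for sulfur, giving (2S,3S,4S)-4-(benzylsulfanyl)-7,8-bis(benzyloxy)-2-[4-(benzyloxy)phenyl]chroman-3-ol F2. AgBF4 in THF/CH2Cl2 at 0 °C then ionises the C4–S bond in the presence of 10 (3 eq), and the C4 carbenium ion is captured at C6 of 10 anti to the 3-OH to give 12. This thiophilic activation leaves the acetates of 10 alone.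

Step 6, the Woodward cis-hydroxylation on the aryl face. Iodine may add syn to the aryl group (which would give the 2,3-trans-3,4-cis diol), the electron-rich ring A may migrate instead of the acetate participating (ring contraction), or ring A may be iodinated. The fallback replaces neighbouring-group delivery by an oxidation–reduction relay at C4; it sets out from 7 and comes back at 10. NBS in THF/H2O gives the trans-bromohydrin (2R,3S,4R)-3-bromo-7,8-bis(benzyloxy)-2-[4-(benzyloxy)phenyl]chroman-4-ol F3 (bromine anti to the aryl group, water at C4). K2CO3 in MeOH closes it to the oxirane on the aryl face, (2R,3R,4R)-7,8-bis(benzyloxy)-2-[4-(benzyloxy)phenyl]-3,4-epoxychroman F4. Dilute HClO4 in THF/H2O at 0 °C opens F4 at benzylic C4 to the 2,3-cis-3,4-trans-diol (2R,3R,4S)-7,8-bis(benzyloxy)-2-[4-(benzyloxy)phenyl]chroman-3,4-diol F5. MnO2 in CH2Cl2 oxidises only the benzylic alcohol, giving the cis-dihydroflavonol (2R,3S)-7,8-bis(benzyloxy)-2-[4-(benzyloxy)phenyl]-3-hydroxychroman-4-one F6. NaBH4 in MeOH/THF at −20 °C delivers hydride anti to the axial 3-OH, giving the all-cis diol (2R,3R,4R)-7,8-bis(benzyloxy)-2-[4-(benzyloxy)phenyl]chroman-3,4-diol F7. Ac2O/pyridine then gives 10.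

Step 9, the final hydrogenolysis. Once the 7-OH of the lower unit is free, its C4–OH is a para-hydroxybenzylic alcohol and may be lost by hydrogenolysis. The fallback unveils this hydroxyl only after debenzylation; it sets out from 13 and comes back at 14. MnO2 in CH2Cl2 oxidises the single benzylic alcohol of 13 to the ketone, hexa-O-benzyl-ent-oritin-(4β→6)-[(2R,3S)-7,8,4'-trihydroxy-2,3-cis-dihydroflavonol] F8. H2 with Pd(OH)2/C in THF/MeOH removes the benzyl groups to give the free phenolic ketone ent-oritin-(4β→6)-[(2R,3S)-7,8,4'-trihydroxy-2,3-cis-dihydroflavonol] F9. NaBH4 in EtOH at 0 °C under argon reduces the ketone from the face anti to the axial 3-OH to give 14.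

Further compounds

F1 | step 7 | (2S,3R,4R)-7,8-bis(benzyloxy)-2-[4-(benzyloxy)phenyl]chroman-3,4-diol (2,3-trans-3,4-cis) | C(c1ccccc1)Oc1ccc(cc1)[C@@H]1Oc2c(OCc3ccccc3)c(OCc3ccccc3)ccc2[C@@H](O)[C@H]1O
F2 | step 7 | (2S,3S,4S)-4-(benzylsulfanyl)-7,8-bis(benzyloxy)-2-[4-(benzyloxy)phenyl]chroman-3-ol (2,3-trans-3,4-trans, 4β-S) | C(c1ccccc1)Oc1ccc(cc1)[C@@H]1Oc2c(OCc3ccccc3)c(OCc3ccccc3)ccc2[C@H](SCc2ccccc2)[C@H]1O
F3 | step 6 | (2R,3S,4R)-3-bromo-7,8-bis(benzyloxy)-2-[4-(benzyloxy)phenyl]chroman-4-ol (2,3-trans-3,4-trans) | C(c1ccccc1)Oc1ccc(cc1)[C@H]1Oc2c(OCc3ccccc3)c(OCc3ccccc3)ccc2[C@@H](O)[C@@H]1Br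
F4 | step 6 | (2R,3R,4R)-7,8-bis(benzyloxy)-2-[4-(benzyloxy)phenyl]-3,4-epoxychroman (oxirane cis to the 2-aryl group) | C(c1ccccc1)Oc1ccc(cc1)[C@H]1Oc2c(OCc3ccccc3)c(OCc3ccccc3)ccc2[C@H]2O[C@@H]12
F5 | step 6 | (2R,3R,4S)-7,8-bis(benzyloxy)-2-[4-(benzyloxy)phenyl]chroman-3,4-diol (2,3-cis-3,4-trans) | C(c1ccccc1)Oc1ccc(cc1)[C@H]1Oc2c(OCc3ccccc3)c(OCc3ccccc3)ccc2[C@H](O)[C@H]1O
F6 | step 6 | (2R,3S)-7,8-bis(benzyloxy)-2-[4-(benzyloxy)phenyl]-3-hydroxychroman-4-one (2,3-cis) | C(c1ccccc1)Oc1ccc(cc1)[C@H]1Oc2c(OCc3ccccc3)c(OCc3ccccc3)ccc2C(=O)[C@H]1O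
F7 | step 6 | (2R,3R,4R)-7,8-bis(benzyloxy)-2-[4-(benzyloxy)phenyl]chroman-3,4-diol (all-cis) | C(c1ccccc1)Oc1ccc(cc1)[C@H]1Oc2c(OCc3ccccc3)c(OCc3ccccc3)ccc2[C@@H](O)[C@H]1O
F8 | step 9 | hexa-O-benzyl dimer with the lower unit as (2R,3S)-3-hydroxychroman-4-one | C(c6ccccc6)Oc1ccc([C@H]2Oc3c(cc([C@H]4c5ccc(OCc6ccccc6)c(OCc6ccccc6)c5O[C@@H](c5ccc(OCc6ccccc6)cc5)[C@@H]4O)c(OCc6ccccc6)c3OCc6ccccc6)C(=O)[C@H]2O)cc1
F9 | step 9 | free phenolic dimer with the lower unit as (2R,3S)-3-hydroxychroman-4-one | Oc1ccc([C@H]2Oc3c(cc([C@H]4c5ccc(O)c(O)c5O[C@@H](c5ccc(O)cc5)[C@@H]4O)c(O)c3O)C(=O)[C@H]2O)cc1
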